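The depside is cut at its aryl ester, and both halves are traced to one resorcylate. Ring A and ring B each carry the carboxyl carbon at C1, heptyl at C2 and oxygen at C4 and C6, the meta-related oxygen pattern left by a cyclised tetraketide chain. The key step exploits this pattern. Linear benzyl 3,5,7-trioxotetradecanoate, made from a diketo-dioxinone by acylketene capture with benzyl alcohol, closes by bonding chain C2 to the C7 ketone (ring bond C1–C2) and aromatises. This sets ring, heptyl, carboxyl and both oxygens in one operation. In the product the C6 hydroxyl is hydrogen-bonded to the ester, so the free C4 hydroxyl is acylated selectively without protecting groups.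

Key step: step 4

Remark on the structure: the target has no stereocentre and no double-bond geometry, so no stereocontrol is required.
Remark on ring B: it bears heptyl, not methyl, next to its carbonyl and is the O,O-dimethyl ether of the ring A acid. A C-methyl resorcylate would lack six carbons, so ring B is taken from the key-step product itself.
Remark on tautomers: the polycarbonyl compounds are drawn all-keto but will exist as keto–enol mixtures.

Step 1
Reactants: 1 2,2,6-trimethyl-4H-1,3-dioxin-4-one; 2 acetyl chloride
Product: 4 2,2-dimethyl-6-(2-oxopropyl)-4H-1,3-dioxin-4-one, via lithium dienolate 3 (not isolated)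
Conditions: LiN(SiMe3)2 (1.0 M in THF, 1.05 equiv), THF, −78 °C; then 2 (0.5 equiv relative to 1), −78 to −20 °C; 1 M aq. HCl quench
Reagents that add atoms: none
Why: This is a vinylogous Claisen-type C-acylation in which the dioxinone dienolate reacts with acid chlorides at its γ-carbon (the former C6 methyl), and keeping the chloride limiting lets surplus dienolate absorb the acidic proton of the new β-keto system.

Step 2
Reactants: 4 2,2-dimethyl-6-(2-oxopropyl)-4H-1,3-dioxin-4-one; 5 octanoyl chloride
Product: 7 6-(2,4-dioxoundecyl)-2,2-dimethyl-4H-1,3-dioxin-4-one, via dilithium dianion 6 (not isolated)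
Conditions: LiN(i-Pr)2 (2.1 equiv relative to 4), THF, −78 °C; then 5 (0.5 equiv relative to 4), −78 °C; 1 M aq. HCl quench at low temperature; surplus 4 recovered
Reagents that add atoms: none
Why: This is a β-dicarbonyl dianion acylation (Claisen type) in which the terminal carbanion, formed last and least stabilised, is the most nucleophilic site, so the octanoyl group should enter at the methyl terminus while surplus dianion takes up the newly acidic proton.

Step 3
Reactants: 7 6-(2,4-dioxoundecyl)-2,2-dimethyl-4H-1,3-dioxin-4-one; 8 benzyl alcohol
Product: 10 benzyl 3,5,7-trioxotetradecanoate, via acylketene 9 (not isolated)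
Conditions: 8 (1.1 equiv), PhMe, 110 °C; concentrated and carried on without chromatography
Reagents that add atoms: none
Why: A thermal retro-hetero-Diels–Alder fragmentation of the dioxinone expels acetone, and the primary alcohol adds to the acylketene under neutral conditions faster than the chain's own enols do, giving the β-keto ester.

Step 4
Reactants: 10 benzyl 3,5,7-trioxotetradecanoate
Product: 12 benzyl 2-heptyl-4,6-dihydroxybenzoate, via aldol carbinol 11 (not isolated)
Conditions: Cs2CO3 (2 equiv), CH2Cl2–i-PrOH, rt; then HCl (4 M in dioxane) to acidic pH, rt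
Reagents that add atoms: none
Why: Cs2CO3 enolises the chain reversibly, the C2 enolate (flanked by the ester and the C3 ketone) adds to the C7 ketone to give carbinol 11, and acid then expels the tertiary hydroxyl as one molecule of water, after which the C3 and C5 carbonyls tautomerise to the C6 and C4 phenols of the arene. The reaction type is the known biomimetic intramolecular aldol condensation–aromatisation of dioxinone-derived 3,5,7-triketo esters to 6-alkyl-2,4-dihydroxybenzoates. The single ring closes 6-exo-trig at the ketone; written through the C2=C3 enolate it is 6-(enolendo)-exo-trig, written through the ester enolate 6-(enolexo)-exo-trig, and both modes are favoured for six-membered rings. No stereocentre is kept, since the two formed in 11 are erased on aromatisation. The step needs the C2-to-C7 aldol to outrun the Claisen closure (C6 onto the ester carbon C1, leading to an acylphloroglucinol) and the attack of the C5 enol oxygen on C1 (leading to a 4-hydroxy-2-pyrone). The substrate secures this because the C7 dialkyl ketone is more electrophilic than the ester carbonyl, both rival closures must expel benzyl oxide from a tetrahedral intermediate, which a carbonate base at room temperature promotes poorly, and only the aldol channel is drained irreversibly by aromatisation.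

Step 5
Reactants: 12 benzyl 2-heptyl-4,6-dihydroxybenzoate (first portion)
Product: 13 benzyl 2-heptyl-4,6-dimethoxybenzoate
Conditions: MeI (5 equiv), K2CO3 (4 equiv), DMF, 50 °C
Reagents that add atoms: methyl iodide, CI
Why: In this Williamson ether synthesis, excess reagent and gentle heating should etherify both the free C4 phenoxide and the less reactive hydrogen-bonded C6 phenol, while the doubly ortho-substituted benzyl ester is inert.

Step 6
Reactants: 13 benzyl 2-heptyl-4,6-dimethoxybenzoate
Product: 14 2-heptyl-4,6-dimethoxybenzoic acid
Conditions: H2 (1 atm), Pd/C (10 wt% Pd), EtOAc, rt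
Reagents that add atoms: none
Why: Catalytic hydrogenolysis of the benzylic C–O bond frees the hindered acid under neutral conditions, avoiding a forcing saponification and leaving the aryl methyl ethers untouched.

Step 7
Reactants: 14 2-heptyl-4,6-dimethoxybenzoic acid; 12 benzyl 2-heptyl-4,6-dihydroxybenzoate (second portion)
Product: 16 benzyl 2-heptyl-4-[(2-heptyl-4,6-dimethoxybenzoyl)oxy]-6-hydroxybenzoate, via mixed anhydride 15 (not isolated)
Conditions: (CF3CO)2O (3 equiv), PhMe, 0 °C to rt; aq. NaHCO3 work-up
Reagents that add atoms: none
Why: In this mixed-anhydride esterification, a standard way of joining depside halves, the electron-rich hindered acid becomes an acylium-like donor that should acylate the exposed C4 hydroxyl, whereas the C6 hydroxyl is tied to the ester carbonyl by its hydrogen bond and any aryl trifluoroacetate falls off on work-up.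

Step 8
Reactants: 16 benzyl 2-heptyl-4-[(2-heptyl-4,6-dimethoxybenzoyl)oxy]-6-hydroxybenzoate
Product: 17 benzyl 2-heptyl-4-[(2-heptyl-4,6-dimethoxybenzoyl)oxy]-6-methoxybenzoate
Conditions: MeI (4 equiv), K2CO3 (1.5 equiv), dry DMF, rt
Reagents that add atoms: methyl iodide, CI
Why: In this Williamson ether synthesis the only acidic site left is the C6 phenol, and the depside ester should survive anhydrous carbonate because its carbonyl is shielded by the ortho heptyl and ortho methoxy groups and lies meta to the phenoxide, out of reach for acyl migration.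

Step 9
Reactants: 17 benzyl 2-heptyl-4-[(2-heptyl-4,6-dimethoxybenzoyl)oxy]-6-methoxybenzoate
Product: 18 2-heptyl-4-[(2-heptyl-4,6-dimethoxybenzoyl)oxy]-6-methoxybenzoic acid (CNP0300299.0)
Conditions: H2 (1 atm), Pd/C (10 wt% Pd), EtOAc, rt
Reagents that add atoms: none
Why: Catalytic hydrogenolysis cleaves only the benzylic C–O bond, so the acid is released without any nucleophile or base that could attack the aryl ester joining the two rings.

Compound list
1 | 2,2,6-trimethyl-4H-1,3-dioxin-4-one | CC1=CC(=O)OC(C)(C)O1 | starting material
2 | acetyl chloride | CC(=O)Cl | starting material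
3 | lithium dienolate of 1, lithium 2,2-dimethyl-6-methylidene-1,3-dioxin-4-olate (not isolated) | [Li+].C=C1C=C([O-])OC(C)(C)O1 | intermediate
4 | 2,2-dimethyl-6-(2-oxopropyl)-4H-1,3-dioxin-4-one | CC(=O)CC1=CC(=O)OC(C)(C)O1 | intermediate
5 | octanoyl chloride | CCCCCCCC(=O)Cl | starting material
6 | dilithium dianion of 4, deprotonated at the internal CH2 and at the terminal CH3 (not isolated) | [Li+].[Li+].C=C([O-])C=C1C=C([O-])OC(C)(C)O1 | intermediate
7 | 6-(2,4-dioxoundecyl)-2,2-dimethyl-4H-1,3-dioxin-4-one | CCCCCCCC(=O)CC(=O)CC1=CC(=O)OC(C)(C)O1 | intermediate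
8 | benzyl alcohol | OCc1ccccc1 | starting material
9 | acylketene, tetradec-1-ene-1,3,5,7-tetraone (not isolated) | CCCCCCCC(=O)CC(=O)CC(=O)C=C=O | intermediate
10 | benzyl 3,5,7-trioxotetradecanoate | CCCCCCCC(=O)CC(=O)CC(=O)CC(=O)OCc1ccccc1 | intermediate
11 | benzyl 2-heptyl-2-hydroxy-4,6-dioxocyclohexane-1-carboxylate, diastereomer and enol mixture (not isolated) | CCCCCCCC1(O)CC(=O)CC(=O)C1C(=O)OCc1ccccc1 | intermediate
12 | benzyl 2-heptyl-4,6-dihydroxybenzoate | CCCCCCCc1cc(O)cc(O)c1C(=O)OCc1ccccc1 | intermediate
13 | benzyl 2-heptyl-4,6-dimethoxybenzoate | CCCCCCCc1cc(OC)cc(OC)c1C(=O)OCc1ccccc1 | intermediate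
14 | 2-heptyl-4,6-dimethoxybenzoic acid | CCCCCCCc1cc(OC)cc(OC)c1C(=O)O | intermediate
15 | 2-heptyl-4,6-dimethoxybenzoic trifluoroacetic anhydride (not isolated) | CCCCCCCc1cc(OC)cc(OC)c1C(=O)OC(=O)C(F)(F)F | intermediate
16 | benzyl 2-heptyl-4-[(2-heptyl-4,6-dimethoxybenzoyl)oxy]-6-hydroxybenzoate | CCCCCCCc1cc(OC(=O)c2c(CCCCCCC)cc(OC)cc2OC)cc(O)c1C(=O)OCc1ccccc1 | intermediate
17 | benzyl 2-heptyl-4-[(2-heptyl-4,6-dimethoxybenzoyl)oxy]-6-methoxybenzoate | CCCCCCCc1cc(OC(=O)c2c(CCCCCCC)cc(OC)cc2OC)cc(OC)c1C(=O)OCc1ccccc1 | intermediate
18 | 2-heptyl-4-[(2-heptyl-4,6-dimethoxybenzoyl)oxy]-6-methoxybenzoic acid | CCCCCCCc1cc(OC(=O)c2c(CCCCCCC)cc(OC)cc2OC)cc(OC)c1C(=O)O | target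

Total step count: 9
Longest linear sequence: 9 steps (1 → 4 → 7 → 10 → 12 → 13 → 14 → 16 → 17 → 18). The ring B branch runs through the shared intermediate 12, and the second portion of 12 enters at step 7.

Steps most likely to fail

Step 4. The chain may fold the wrong way, through attack on the ester carbonyl by C6 or by the C5 enol oxygen, or it may fragment by retro-Claisen scission under base. The fallback sets out from 7 and comes back at 12. The ring is closed before the dioxinone is opened. Et3N in CH2Cl2 at rt should make the dioxinone α-carbon add to the heptyl ketone, forming the same C–C bond, and aromatise to 5-heptyl-7-hydroxy-2,2-dimethyl-4H-1,3-benzodioxin-4-one F1. The carboxyl carbon is locked in the acetonide throughout, so neither rival closure has an acyl carbon to attack. NaOCH2Ph (from 8 and NaH, in excess so that the phenol is covered) in warm THF should then open the benzodioxinone by acyl substitution, with loss of acetone, to give 12.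

Step 2. The hard dianion may be O-acylated or acylated more than once, or it may be quenched by proton transfer from the enolisable acid chloride and from the product. The fallback sets out from 1 (as its dienolate 3) and comes back at 7. It replaces the dianion by a soft magnesium enolate bearing a traceless activating ester.
- Purchased mono-allyl malonate and oxalyl chloride (catalytic DMF, CH2Cl2) give allyl 3-chloro-3-oxopropanoate F2.
- F2 acylates dienolate 3 at −78 °C to give allyl 4-(2,2-dimethyl-4-oxo-4H-1,3-dioxin-6-yl)-3-oxobutanoate F3.
- MgCl2, pyridine and 5 in CH2Cl2 at 0 °C should C-acylate the carbon between ester and ketone, giving allyl 2-[(2,2-dimethyl-4-oxo-4H-1,3-dioxin-6-yl)acetyl]-3-oxodecanoate F4.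
- Pd(PPh3)4 (catalytic, zerovalent palladium) with morpholine removes the allyl group (Tsuji–Trost deallylation), and the resulting acid decarboxylates spontaneously to 7.

Step 8. Etherification of the hydrogen-bonded and flanked C6 hydroxyl may be slow. Base would then have time to cleave or transacylate the ester between the rings. The fallback sets out from 12 and comes back at 17. It places the methyl group before the depside bond exists.
- Allyl bromide (1 equiv) and K2CO3 in acetone at rt should etherify only the free C4 hydroxyl, giving benzyl 2-heptyl-6-hydroxy-4-(prop-2-enyloxy)benzoate F5.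
- MeI and K2CO3 in DMF at 50 °C give benzyl 2-heptyl-6-methoxy-4-(prop-2-enyloxy)benzoate F6.
- Pd(PPh3)4 and morpholine release benzyl 2-heptyl-4-hydroxy-6-methoxybenzoate F7.
- F7 is joined to 14 under the conditions of step 7 to give 17.

Further compounds
F1 | step 4 | 5-heptyl-7-hydroxy-2,2-dimethyl-4H-1,3-benzodioxin-4-one | CCCCCCCc1cc(O)cc2OC(C)(C)OC(=O)c12
F2 | step 2 | allyl 3-chloro-3-oxopropanoate | C=CCOC(=O)CC(=O)Cl
F3 | step 2 | allyl 4-(2,2-dimethyl-4-oxo-4H-1,3-dioxin-6-yl)-3-oxobutanoate | C=CCOC(=O)CC(=O)CC1=CC(=O)OC(C)(C)O1
F4 | step 2 | allyl 2-[(2,2-dimethyl-4-oxo-4H-1,3-dioxin-6-yl)acetyl]-3-oxodecanoate | CCCCCCCC(=O)C(C(=O)OCC=C)C(=O)CC1=CC(=O)OC(C)(C)O1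
F5 | step 8 | benzyl 2-heptyl-6-hydroxy-4-(prop-2-enyloxy)benzoate | CCCCCCCc1cc(OCC=C)cc(O)c1C(=O)OCc1ccccc1
F6 | step 8 | benzyl 2-heptyl-6-methoxy-4-(prop-2-enyloxy)benzoate | CCCCCCCc1cc(OCC=C)cc(OC)c1C(=O)OCc1ccccc1
F7 | step 8 | benzyl 2-heptyl-4-hydroxy-6-methoxybenzoate | CCCCCCCc1cc(O)cc(OC)c1C(=O)OCc1ccccc1
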